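Retrosynthetic cuts (target numbered as a pentadeca-2,6,12-trienoic acid: C-1 = CO2H, C-9 = stereocentre, C-12 bears CO2Me, C-15 is bonded to the butenolide): C-5–C-6 (sp3–sp2, last C–C bond); C-2=C-3 and C-12=C-13 (two Z-selective Horner–Wadsworth–Emmons olefinations); C-11–C-12 (phosphonate alkylation); C-15–butenolide C-4′ (B-alkyl Suzuki); C-8–C-9 (auxiliary-controlled enolate alkylation).
Feature used by the key step: C-6 is the CH3-bearing sp2 carbon of the acyclic 6E alkene and C-5 is an unbranched primary CH2 lying δ to C-1, so an (E)-2-iodoalk-2-ene and a primary homoallylic alkylzinc can be joined there with retention; no ring is closed, and the only ring (butenolide O-1′/C-2′(=O)/C-3′=C-4′/C-5′H2), the C-12 methyl ester and the protected C-1 ester are inert to RZnX and Pd(0).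
Forward, eastern half (C-6 to C-15): but-2-yn-1-ol → (E)-3-iodobut-2-enyl bromide → alkylation of a succinate-derived acyl oxazolidinone (sets C-9) → acyl C=O turned into the isopropenyl group → C-11 iodide → phosphonate → Z-olefination with the butenolide aldehyde, whose ring is bought intact as 4-bromofuran-2(5H)-one.
Forward, western half (C-1 to C-5): silylethyl diaryl phosphonoacetate → homoprenylation → Z-olefination → primary bromide; the two carboxyl groups are therefore different from the start (methyl ester east, fluoride-labile ester west).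
Union: a Pd-catalysed alkyl–alkenyl Negishi coupling joins the two fully functionalised halves and completes the whole carbon skeleton with every alkene and the stereocentre in place; fluoride then frees the acid.
Stereochemistry: C-9 (S) from the (R)-4-benzyloxazolidinone-directed alkylation; 6E from syn-hydrozirconation/iodination, carried through with retention; 2Z and 12Z from kinetically controlled phosphonate olefinations.

Key step: step 19

Remark on the structure: the SMILES is read as 9S, 6E and 2Z,12Z (in each enoate the carboxyl carbon is cis to the β-CH2 group).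

Step 1
Reactants: 1 but-2-yn-1-ol
Product: 3 (2E)-3-iodobut-2-en-1-ol (I trans to CH2OH), via alkenylzirconocene alkoxide 2 (not isolated)
Conditions: Cp2Zr(H)Cl (2.3 equiv), THF, 0 °C → rt; then I2, −78 → 0 °C
Reagents that add atoms: iodine, II
Why: Hydrozirconation–iodination: after the first equivalent of the Schwartz reagent has turned OH into a zirconium alkoxide, Zr–H adds syn across the alkyne and, under equilibration by the excess hydride, zirconium should rest on C-3 (the carbon that carries only CH3), so that iodinolysis with retention gives the E iodide.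

Step 2
Reactants: 3 (2E)-3-iodobut-2-en-1-ol
Product: 4 (2E)-1-bromo-3-iodobut-2-ene
Conditions: CBr4, PPh3, CH2Cl2, 0 °C
Reagents that add atoms: carbon tetrabromide, BrC(Br)(Br)Br
Why: Appel bromination (SN2 at the primary allylic carbon of the oxyphosphonium salt) should leave the vinyl iodide and the E geometry untouched.

Step 3
Reactants: 5 (4R)-4-benzyl-1,3-oxazolidin-2-one; 6 4-tert-butoxy-4-oxobutanoic acid (mono-tert-butyl succinate)
Product: 8 tert-butyl 4-[(4R)-4-benzyl-2-oxo-1,3-oxazolidin-3-yl]-4-oxobutanoate, via mixed pivalic anhydride 7 (not isolated)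
Conditions: 6, PivCl, Et3N, THF, −20 °C; then 5, LiCl, −20 °C → rt
Reagents that add atoms: none
Why: N-Acylation of the oxazolidinone by the mixed pivalic anhydride under LiCl/Et3N activation, in which the nucleophile attacks the less hindered succinyl carbonyl.

Step 4
Reactants: 8 tert-butyl 4-[(4R)-4-benzyl-2-oxo-1,3-oxazolidin-3-yl]-4-oxobutanoate; 4 (2E)-1-bromo-3-iodobut-2-ene
Product: 10 tert-butyl (3R,5E)-3-{[(4R)-4-benzyl-2-oxo-1,3-oxazolidin-3-yl]carbonyl}-6-iodohept-5-enoate, via sodium Z-enolate 9 (not isolated)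
Conditions: NaHMDS, THF, −78 °C; then 4, −78 → −45 °C
Reagents that add atoms: none
Why: Evans asymmetric alkylation: NaHMDS removes the more acidic imide α-proton, and the chelated (Z)-enolate is alkylated by the reactive allylic bromide on the face opposite to the benzyl group, which sets the future C-9 centre (3R here).

Step 5
Reactants: 10 tert-butyl (3R,5E)-3-{[(4R)-4-benzyl-2-oxo-1,3-oxazolidin-3-yl]carbonyl}-6-iodohept-5-enoate
Product: 11 tert-butyl (3R,5E)-6-iodo-3-[methoxy(methyl)carbamoyl]hept-5-enoate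
Conditions: MeNH(OMe)·HCl, AlMe3, CH2Cl2, −10 °C → rt
Reagents that add atoms: N,O-dimethylhydroxylamine hydrochloride, CNOC.Cl
Why: Weinreb amide formation by aluminium-amide transamination at the exocyclic imide carbonyl, which the hindered tert-butyl ester and the vinyl iodide should survive, with recovery of the auxiliary.

Step 6
Reactants: 11 tert-butyl (3R,5E)-6-iodo-3-[methoxy(methyl)carbamoyl]hept-5-enoate
Product: 12 tert-butyl (3R,5E)-3-acetyl-6-iodohept-5-enoate
Conditions: MeMgBr, THF, −78 → 0 °C; aqueous work-up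
Reagents that add atoms: methylmagnesium bromide, C[Mg]Br
Why: Weinreb ketone synthesis: the magnesium-chelated tetrahedral adduct stops at single addition and shields the α-centre from enolisation, while the tert-butyl ester and the vinyl iodide do not react with MeMgBr at or below 0 °C.

Step 7
Reactants: 12 tert-butyl (3R,5E)-3-acetyl-6-iodohept-5-enoate
Product: 13 tert-butyl (3R,5E)-6-iodo-3-(prop-1-en-2-yl)hept-5-enoate
Conditions: Ph3PCH3Br, KOtBu, THF, 0 °C; then 12, 0 °C
Reagents that add atoms: methyltriphenylphosphonium bromide, C[P+](c1ccccc1)(c1ccccc1)c1ccccc1.[Br-]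
Why: Wittig methylenation of the methyl ketone with a lithium-free ylide at 0 °C, where addition to the carbonyl should outrun enolisation towards the adjacent stereocentre, turns the acyl carbon into the isopropenyl group.

Step 8
Reactants: 13 tert-butyl (3R,5E)-6-iodo-3-(prop-1-en-2-yl)hept-5-enoate
Product: 14 (3R,5E)-6-iodo-3-(prop-1-en-2-yl)hept-5-en-1-ol
Conditions: DIBAL-H (3 equiv), CH2Cl2, −78 → 0 °C; Rochelle salt work-up
Reagents that add atoms: none
Why: DIBAL-H reduction of the tert-butyl ester to the primary alcohol, a hydride transfer that leaves the vinyl iodide and both alkenes alone.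

Step 9
Reactants: 14 (3R,5E)-6-iodo-3-(prop-1-en-2-yl)hept-5-en-1-ol
Product: 15 (2E,5R)-2,7-diiodo-5-(prop-1-en-2-yl)hept-2-ene
Conditions: I2, PPh3, imidazole, CH2Cl2, 0 °C → rt
Reagents that add atoms: iodine, II
Why: Garegg–Samuelsson (Appel-type) iodination of the primary alcohol by SN2 displacement of the oxyphosphonium group; the stereocentre is not involved.

Step 10
Reactants: 15 (2E,5R)-2,7-diiodo-5-(prop-1-en-2-yl)hept-2-ene; 16 methyl 2-[bis(2,2,2-trifluoroethoxy)phosphoryl]acetate
Product: 18 methyl (5S,7E)-2-[bis(2,2,2-trifluoroethoxy)phosphoryl]-8-iodo-5-(prop-1-en-2-yl)non-7-enoate (both C-2 epimers), via sodium phosphonoacetate 17 (not isolated)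
Conditions: 16 (2 equiv), NaH, DMF, 0 °C; then 15, rt → 50 °C
Reagents that add atoms: none
Why: SN2 C-alkylation of the stabilised phosphonoacetate carbanion by the unhindered primary iodide (the vinyl iodide cannot react), with excess phosphonate used against dialkylation; the descriptor changes from R to S only because the CIP priorities of the two chains change.

Step 11
Reactants: 19 3,3-diethoxyprop-1-ene (acrolein diethyl acetal); 20 4-bromofuran-2(5H)-one
Product: 22 4-(3,3-diethoxypropyl)furan-2(5H)-one, via B-(3,3-diethoxypropyl)-9-BBN 21 (not isolated)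
Conditions: 19, 9-BBN-H, THF, 0 °C → rt; then 20, PdCl2(dppf) (5 mol %), K3PO4, DMF/H2O, rt
Reagents that add atoms: none
Why: Anti-Markovnikov hydroboration of the terminal alkene with 9-BBN-H followed by B-alkyl Suzuki–Miyaura coupling at the electron-poor C–Br bond of the bromobutenolide, with a mild phosphate base so that the lactone ring stays closed.

Step 12
Reactants: 22 4-(3,3-diethoxypropyl)furan-2(5H)-one
Product: 23 3-(5-oxo-2,5-dihydrofuran-3-yl)propanal
Conditions: 1 M HCl, THF, rt
Reagents that add atoms: water, O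
Why: Acid-catalysed acetal hydrolysis, to which the butenolide is stable; the enolisable aldehyde is used without storage.

Step 13
Reactants: 18 methyl (5S,7E)-2-[bis(2,2,2-trifluoroethoxy)phosphoryl]-8-iodo-5-(prop-1-en-2-yl)non-7-enoate; 23 3-(5-oxo-2,5-dihydrofuran-3-yl)propanal
Product: 25 methyl (2Z)-2-[(3S,5E)-6-iodo-3-(prop-1-en-2-yl)hept-5-en-1-yl]-5-(5-oxo-2,5-dihydrofuran-3-yl)pent-2-enoate, via potassium phosphonate 24 (not isolated)
Conditions: 18, KHMDS, 18-crown-6, THF, −78 °C; then 23, −78 °C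
Reagents that add atoms: none
Why: Still–Gennari variant of the Horner–Wadsworth–Emmons olefination: the electron-poor trifluoroethyl phosphonate with a dissociated potassium counter-ion adds irreversibly and eliminates fast, which should give the (Z)-2-alkyl-2-enoate (CO2Me cis to the new β-CH2) under kinetic control, and the weakly basic phosphonate anion should not attack the butenolide.

Step 14
Reactants: 26 bromoacetyl bromide; 27 2-(trimethylsilyl)ethanol
Product: 28 2-(trimethylsilyl)ethyl 2-bromoacetate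
Conditions: pyridine, CH2Cl2, 0 °C
Reagents that add atoms: none
Why: O-Acylation of the primary alcohol by the acid bromide (esterification) with pyridine as acid scavenger.

Step 15
Reactants: 28 2-(trimethylsilyl)ethyl 2-bromoacetate; 29 diphenyl phosphite
Product: 30 2-(trimethylsilyl)ethyl 2-(diphenoxyphosphoryl)acetate
Conditions: Et3N, CH2Cl2, 0 °C → rt
Reagents that add atoms: none
Why: Michaelis–Becker P-alkylation of the phosphite anion by the α-bromo ester, the standard entry to diaryl phosphonoacetates for Ando-type olefinations.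

Step 16
Reactants: 30 2-(trimethylsilyl)ethyl 2-(diphenoxyphosphoryl)acetate; 31 5-bromo-2-methylpent-2-ene
Product: 33 2-(trimethylsilyl)ethyl 2-(diphenoxyphosphoryl)-6-methylhept-5-enoate (racemic), via sodium phosphonoacetate 32 (not isolated)
Conditions: NaH, DMSO, rt; then 31, NaI (cat.), rt
Reagents that add atoms: none
Why: SN2 C-alkylation of the phosphonoacetate carbanion by the primary homoprenyl bromide (iodide catalysis) installs the 4-methylpent-3-enyl chain at the future C-2.

Step 17
Reactants: 33 2-(trimethylsilyl)ethyl 2-(diphenoxyphosphoryl)-6-methylhept-5-enoate; 34 3-[(tert-butyldimethylsilyl)oxy]propanal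
Product: 36 2-(trimethylsilyl)ethyl (2Z)-5-[(tert-butyldimethylsilyl)oxy]-2-(4-methylpent-3-en-1-yl)pent-2-enoate, via sodium phosphonate 35 (not isolated)
Conditions: 33, NaH, THF, 0 °C; then 34, −78 → −20 °C
Reagents that add atoms: none
Why: Ando-type Z-selective Horner–Wadsworth–Emmons olefination: the diaryl phosphonate eliminates faster than its adducts equilibrate, which should place the ester cis to the new β-CH2 (2Z), and the low temperature keeps the β-silyloxy aldehyde from eliminating.

Step 18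
Reactants: 36 2-(trimethylsilyl)ethyl (2Z)-5-[(tert-butyldimethylsilyl)oxy]-2-(4-methylpent-3-en-1-yl)pent-2-enoate
Product: 37 2-(trimethylsilyl)ethyl (2Z)-5-bromo-2-(4-methylpent-3-en-1-yl)pent-2-enoate
Conditions: Ph3PBr2, CH2Cl2, 0 °C → rt
Reagents that add atoms: dibromotriphenylphosphorane, BrP(Br)(c1ccccc1)(c1ccccc1)c1ccccc1
Why: Direct conversion of the silyl ether into the bromide with Ph3PBr2 (O-phosphonium formation with loss of the silyl bromide, then SN2 by bromide), chosen so that the free δ-hydroxy (Z)-ester, which would close to the unsaturated δ-lactone, never appears.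

Step 19
Reactants: 37 2-(trimethylsilyl)ethyl (2Z)-5-bromo-2-(4-methylpent-3-en-1-yl)pent-2-enoate; 25 methyl (2Z)-2-[(3S,5E)-6-iodo-3-(prop-1-en-2-yl)hept-5-en-1-yl]-5-(5-oxo-2,5-dihydrofuran-3-yl)pent-2-enoate
Product: 39 2-(trimethylsilyl)ethyl (2Z,6E,9S,12Z)-12-(methoxycarbonyl)-6-methyl-2-(4-methylpent-3-en-1-yl)-15-(5-oxo-2,5-dihydrofuran-3-yl)-9-(prop-1-en-2-yl)pentadeca-2,6,12-trienoate, via alkylzinc bromide 38 (not isolated)
Conditions: 37 (1.6 equiv), Zn dust (TMSCl/BrCH2CH2Br-activated), LiCl, THF, 50 °C; then 25, Pd(OAc)2 (5 mol %), SPhos (10 mol %), THF, rt → 40 °C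
Reagents that add atoms: none
Why: LiCl-assisted insertion of zinc into the primary C–Br bond of 37 gives the homoallylic alkylzinc 38, which tolerates its own ester; Pd(0)/SPhos then adds oxidatively into the C(sp2)–I bond of 25 with retention, the alkyl group passes from zinc to palladium, and reductive elimination forms the C-5–C-6 bond. The closest known reaction type is the Pd-catalysed Negishi coupling of functionalised primary alkylzinc halides with 2-iodoalk-2-enes. No ring is closed and no stereocentre is formed; C-9 lies three bonds from the reacting carbon and carries no acidic hydrogen, so its S configuration is not at risk. The step needs retention of the 6E geometry, which the stereoretentive oxidative addition and reductive elimination at the alkenyl–Pd bond secure, and it needs suppression of β-hydride elimination from the alkyl–Pd intermediate, which the bulky biaryl phosphine secures by speeding up reductive elimination. It also needs chemoselectivity: the C–I bond is the only site that Pd(0) enters, and the neutral organozinc should add neither to the two esters nor to the butenolide, while the base-free conditions leave both (Z)-enoates unisomerised.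

Step 20
Reactants: 39 2-(trimethylsilyl)ethyl (2Z,6E,9S,12Z)-12-(methoxycarbonyl)-6-methyl-2-(4-methylpent-3-en-1-yl)-15-(5-oxo-2,5-dihydrofuran-3-yl)-9-(prop-1-en-2-yl)pentadeca-2,6,12-trienoate
Product: 40 (2Z,6E,9S,12Z)-12-(methoxycarbonyl)-6-methyl-2-(4-methylpent-3-en-1-yl)-15-(5-oxo-2,5-dihydrofuran-3-yl)-9-(prop-1-en-2-yl)pentadeca-2,6,12-trienoic acid (target, CNP0162600.1)
Conditions: TBAF, THF, 0 °C → rt; dilute HCl work-up
Reagents that add atoms: none
Why: Fluoride-induced fragmentation of the 2-(trimethylsilyl)ethyl ester (attack at silicon, loss of ethene) should free the C-1 acid without touching the methyl ester, the butenolide or any alkene geometry.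

Compound list
1 | but-2-yn-1-ol | CC#CCO | starting material
2 | (E)-but-2-en-1-ol carrying chloridobis(cyclopentadienyl)zirconium on C-3 (cis to H-2) and on oxygen | C/C(=C\CO[Zr](Cl)(C1C=CC=C1)C1C=CC=C1)[Zr](Cl)(C1C=CC=C1)C1C=CC=C1 | intermediate
3 | (2E)-3-iodobut-2-en-1-ol | C/C(I)=C\CO | intermediate
4 | (2E)-1-bromo-3-iodobut-2-ene | C/C(I)=C\CBr | intermediate
5 | (4R)-4-benzyl-1,3-oxazolidin-2-one | O=C1N[C@H](Cc2ccccc2)CO1 | starting material
6 | 4-tert-butoxy-4-oxobutanoic acid | CC(C)(C)OC(=O)CCC(=O)O | starting material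
7 | 4-tert-butoxy-4-oxobutanoic pivalic anhydride | CC(C)(C)OC(=O)CCC(=O)OC(=O)C(C)(C)C | intermediate
8 | tert-butyl 4-[(4R)-4-benzyl-2-oxo-1,3-oxazolidin-3-yl]-4-oxobutanoate | CC(C)(C)OC(=O)CCC(=O)N1[C@H](Cc2ccccc2)COC1=O | intermediate
9 | sodium (1Z)-1-[(4R)-4-benzyl-2-oxo-1,3-oxazolidin-3-yl]-4-tert-butoxy-4-oxobut-1-en-1-olate | CC(C)(C)OC(=O)C/C=C(\[O-])N1[C@H](Cc2ccccc2)COC1=O.[Na+] | intermediate
10 | tert-butyl (3R,5E)-3-{[(4R)-4-benzyl-2-oxo-1,3-oxazolidin-3-yl]carbonyl}-6-iodohept-5-enoate | O=C(N1[C@H](Cc2ccccc2)COC1=O)[C@H](C/C=C(\C)I)CC(=O)OC(C)(C)C | intermediate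
11 | tert-butyl (3R,5E)-6-iodo-3-[methoxy(methyl)carbamoyl]hept-5-enoate | CON(C)C(=O)[C@H](C/C=C(\C)I)CC(=O)OC(C)(C)C | intermediate
12 | tert-butyl (3R,5E)-3-acetyl-6-iodohept-5-enoate | CC(=O)[C@H](C/C=C(\C)I)CC(=O)OC(C)(C)C | intermediate
13 | tert-butyl (3R,5E)-6-iodo-3-(prop-1-en-2-yl)hept-5-enoate | C=C(C)[C@H](C/C=C(\C)I)CC(=O)OC(C)(C)C | intermediate
14 | (3R,5E)-6-iodo-3-(prop-1-en-2-yl)hept-5-en-1-ol | C=C(C)[C@H](C/C=C(\C)I)CCO | intermediate
15 | (2E,5R)-2,7-diiodo-5-(prop-1-en-2-yl)hept-2-ene | C=C(C)[C@H](C/C=C(\C)I)CCI | intermediate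
16 | methyl 2-[bis(2,2,2-trifluoroethoxy)phosphoryl]acetate | COC(=O)CP(=O)(OCC(F)(F)F)OCC(F)(F)F | starting material
17 | sodium salt of 16 (carbanion at C-2) | COC(=O)[CH-]P(=O)(OCC(F)(F)F)OCC(F)(F)F.[Na+] | intermediate
18 | methyl (5S,7E)-2-[bis(2,2,2-trifluoroethoxy)phosphoryl]-8-iodo-5-(prop-1-en-2-yl)non-7-enoate (both C-2 epimers) | C=C(C)[C@H](C/C=C(\C)I)CCC(C(=O)OC)P(=O)(OCC(F)(F)F)OCC(F)(F)F | intermediate
19 | 3,3-diethoxyprop-1-ene | C=CC(OCC)OCC | starting material
20 | 4-bromofuran-2(5H)-one | BrC1=CC(=O)OC1 | starting material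
21 | 9-(3,3-diethoxypropyl)-9-borabicyclo[3.3.1]nonane | CCOC(CCB1C2CCCC1CCC2)OCC | intermediate
22 | 4-(3,3-diethoxypropyl)furan-2(5H)-one | CCOC(CCC1=CC(=O)OC1)OCC | intermediate
23 | 3-(5-oxo-2,5-dihydrofuran-3-yl)propanal | O=CCCC1=CC(=O)OC1 | intermediate
24 | potassium salt of 18 (carbanion at C-2) | C=C(C)[C@H](C/C=C(\C)I)CC[C-](C(=O)OC)P(=O)(OCC(F)(F)F)OCC(F)(F)F.[K+] | intermediate
25 | methyl (2Z)-2-[(3S,5E)-6-iodo-3-(prop-1-en-2-yl)hept-5-en-1-yl]-5-(5-oxo-2,5-dihydrofuran-3-yl)pent-2-enoate | C=C(C)[C@H](C/C=C(\C)I)CC/C(=C/CCC1=CC(=O)OC1)C(=O)OC | intermediate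
26 | bromoacetyl bromide | BrCC(Br)=O | starting material
27 | 2-(trimethylsilyl)ethanol | C[Si](C)(C)CCO | starting material
28 | 2-(trimethylsilyl)ethyl 2-bromoacetate | BrCC(=O)OCC[Si](C)(C)C | intermediate
29 | diphenyl phosphite | O=[PH](Oc1ccccc1)Oc1ccccc1 | starting material
30 | 2-(trimethylsilyl)ethyl 2-(diphenoxyphosphoryl)acetate | O=C(CP(=O)(Oc1ccccc1)Oc1ccccc1)OCC[Si](C)(C)C | intermediate
31 | 5-bromo-2-methylpent-2-ene | CC(C)=CCCBr | starting material
32 | sodium salt of 30 (carbanion at C-2) | O=C([CH-]P(=O)(Oc1ccccc1)Oc1ccccc1)OCC[Si](C)(C)C.[Na+] | intermediate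
33 | 2-(trimethylsilyl)ethyl 2-(diphenoxyphosphoryl)-6-methylhept-5-enoate (racemic) | CC(C)=CCCC(C(=O)OCC[Si](C)(C)C)P(=O)(Oc1ccccc1)Oc1ccccc1 | intermediate
34 | 3-[(tert-butyldimethylsilyl)oxy]propanal | O=CCCO[Si](C)(C)C(C)(C)C | starting material
35 | sodium salt of 33 (carbanion at C-2) | CC(C)=CCC[C-](C(=O)OCC[Si](C)(C)C)P(=O)(Oc1ccccc1)Oc1ccccc1.[Na+] | intermediate
36 | 2-(trimethylsilyl)ethyl (2Z)-5-[(tert-butyldimethylsilyl)oxy]-2-(4-methylpent-3-en-1-yl)pent-2-enoate | CC(C)=CCC/C(=C/CCO[Si](C)(C)C(C)(C)C)C(=O)OCC[Si](C)(C)C | intermediate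
37 | 2-(trimethylsilyl)ethyl (2Z)-5-bromo-2-(4-methylpent-3-en-1-yl)pent-2-enoate | CC(C)=CCC/C(=C/CCBr)C(=O)OCC[Si](C)(C)C | intermediate
38 | bromido[(3Z)-8-methyl-4-{[2-(trimethylsilyl)ethoxy]carbonyl}nona-3,7-dien-1-yl]zinc | CC(C)=CCC/C(=C/CC[Zn]Br)C(=O)OCC[Si](C)(C)C | intermediate
39 | 2-(trimethylsilyl)ethyl (2Z,6E,9S,12Z)-12-(methoxycarbonyl)-6-methyl-2-(4-methylpent-3-en-1-yl)-15-(5-oxo-2,5-dihydrofuran-3-yl)-9-(prop-1-en-2-yl)pentadeca-2,6,12-trienoate | C=C(C)[C@H](C/C=C(\C)CC/C=C(/CCC=C(C)C)C(=O)OCC[Si](C)(C)C)CC/C(=C/CCC1=CC(=O)OC1)C(=O)OC | intermediate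
40 | (2Z,6E,9S,12Z)-12-(methoxycarbonyl)-6-methyl-2-(4-methylpent-3-en-1-yl)-15-(5-oxo-2,5-dihydrofuran-3-yl)-9-(prop-1-en-2-yl)pentadeca-2,6,12-trienoic acid | C=C(C)[C@H](C/C=C(\C)CC/C=C(/CCC=C(C)C)C(=O)O)CC/C(=C/CCC1=CC(=O)OC1)C(=O)OC | target

Total step count: 20. Longest linear sequence: 12 steps (1, 2, 4–10, 13, 19, 20).

Steps most likely to fail

Step 19. Zinc insertion into the bromide may stay incomplete and the alkylzinc may be protonated, or β-hydride elimination and hydrodeiodination at palladium may consume both halves without joining them. The fallback makes the same C-5–C-6 bond by a B-alkyl Suzuki–Miyaura coupling with a C3 borane and builds the western enoate afterwards. It sets out from 25: borane 21 (from 19 and 9-BBN-H as in step 11) is coupled with 25 (PdCl2(dppf), K3PO4, DMF/THF/H2O, rt) to give methyl (2Z)-2-[(3S,5E)-9,9-diethoxy-6-methyl-3-(prop-1-en-2-yl)non-5-en-1-yl]-5-(5-oxo-2,5-dihydrofuran-3-yl)pent-2-enoate F1. Hydrolysis with 1 M HCl in THF should give methyl (2Z)-2-[(3S,5E)-6-methyl-9-oxo-3-(prop-1-en-2-yl)non-5-en-1-yl]-5-(5-oxo-2,5-dihydrofuran-3-yl)pent-2-enoate F2. Ando-type olefination of F2 with the sodium salt 35 of phosphonate 33 (NaH, THF, −78 → −20 °C) would form the 2Z enoate and come back to the route at 39.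

Step 10. The weakly nucleophilic fluorinated phosphonate anion may attack the iodide too slowly, so that dialkylation and base-induced loss of trifluoroethoxy groups take over on warming. The fallback alkylates the more nucleophilic trimethyl phosphonoacetate and exchanges the ester groups on phosphorus afterwards. It sets out from 15: trimethyl phosphonoacetate, NaH and 15 in DMF give methyl (5S,7E)-2-(dimethoxyphosphoryl)-8-iodo-5-(prop-1-en-2-yl)non-7-enoate F3. Me3SiBr (CH2Cl2, rt) cleaves only the P–OMe groups to methyl (5S,7E)-2-{bis[(trimethylsilyl)oxy]phosphoryl}-8-iodo-5-(prop-1-en-2-yl)non-7-enoate F4. Oxalyl chloride with catalytic DMF gives methyl (5S,7E)-2-(dichlorophosphoryl)-8-iodo-5-(prop-1-en-2-yl)non-7-enoate F5, and CF3CH2OH/Et3N then gives 18, where the route is rejoined.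

Step 13. Kinetic control may be lost through reversible addition of the branched phosphonate anion, which would erode the Z selectivity, and the strong base may trigger self-condensation of the enolisable aldehyde. The fallback uses a diaryl phosphonate whose anion can be made with a weak amine base. It sets out from 15: methyl 2-(diphenoxyphosphoryl)acetate F6 (from methyl bromoacetate and 29 with Et3N, as in step 15) is alkylated with 15 (NaH, DMSO, rt) to methyl (5S,7E)-2-(diphenoxyphosphoryl)-8-iodo-5-(prop-1-en-2-yl)non-7-enoate F7. Olefination of 23 with F7 under NaI/DBU in THF (−78 → 0 °C) should give the Z enoate and come back to the route at 25.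

Further compounds
F1 | step 19 | methyl (2Z)-2-[(3S,5E)-9,9-diethoxy-6-methyl-3-(prop-1-en-2-yl)non-5-en-1-yl]-5-(5-oxo-2,5-dihydrofuran-3-yl)pent-2-enoate | C=C(C)[C@H](C/C=C(\C)CCC(OCC)OCC)CC/C(=C/CCC1=CC(=O)OC1)C(=O)OC
F2 | step 19 | methyl (2Z)-2-[(3S,5E)-6-methyl-9-oxo-3-(prop-1-en-2-yl)non-5-en-1-yl]-5-(5-oxo-2,5-dihydrofuran-3-yl)pent-2-enoate | C=C(C)[C@H](C/C=C(\C)CCC=O)CC/C(=C/CCC1=CC(=O)OC1)C(=O)OC
F3 | step 10 | methyl (5S,7E)-2-(dimethoxyphosphoryl)-8-iodo-5-(prop-1-en-2-yl)non-7-enoate | C=C(C)[C@H](C/C=C(\C)I)CCC(C(=O)OC)P(=O)(OC)OC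
F4 | step 10 | methyl (5S,7E)-2-{bis[(trimethylsilyl)oxy]phosphoryl}-8-iodo-5-(prop-1-en-2-yl)non-7-enoate | C=C(C)[C@H](C/C=C(\C)I)CCC(C(=O)OC)P(=O)(O[Si](C)(C)C)O[Si](C)(C)C
F5 | step 10 | methyl (5S,7E)-2-(dichlorophosphoryl)-8-iodo-5-(prop-1-en-2-yl)non-7-enoate | C=C(C)[C@H](C/C=C(\C)I)CCC(C(=O)OC)P(=O)(Cl)Cl
F6 | step 13 | methyl 2-(diphenoxyphosphoryl)acetate | COC(=O)CP(=O)(Oc1ccccc1)Oc1ccccc1
F7 | step 13 | methyl (5S,7E)-2-(diphenoxyphosphoryl)-8-iodo-5-(prop-1-en-2-yl)non-7-enoate | C=C(C)[C@H](C/C=C(\C)I)CCC(C(=O)OC)P(=O)(Oc1ccccc1)Oc1ccccc1
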